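## Structural features

The target 13 is made of two 1H-pyrrole rings, ring A and ring B, joined by one C2–C2' single bond. Every other ring carbon (C3, C4, C5 and C3', C4', C5') carries bromine, and both nitrogens are free N–H. The molecule is C2-symmetric and has no stereocentre, so any stereocentre met on the way is temporary. The unbrominated 2,2'-bipyrrole core is very electron-rich and prone to oxidation, and N–H polybromopyrroles are sensitive to light and base. Bromine is therefore best put on last, and all six positions at once, which needs no regiocontrol because they are the only C–H positions. The real difficulty is to assemble the α,α'-linked bipyrrole at the aromatic oxidation level without mis-joining the two halves. The key step uses two features of the core. C5 and C5' are unsubstituted carbons next to nitrogen, so each can come from the terminal carbon of an alkyne through an N1–C5 bond. C2 and C2' are vicinal and each bears nitrogen, so the C2–C2' bond with both nitrogens can come from a glyoxal-derived 1,2-diamine. Sulfonyl groups on nitrogen store the two oxidation equivalents that aromatisation needs.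

## Logic of the disconnections

**13 ⇒ 12.** The six C–Br bonds are cut. All six positions of 12 are activated pyrrole C–H positions and are the only ones present, so exhaustive electrophilic substitution needs no selectivity. This strips the target to its C8N2 core. The forward step must brominate six times without oxidising the electron-rich core, which calls for a mild bromine source, low temperature and exclusion of light.

**12 ⇒ 10 (through 11).** Each aromatic ring is traced back to an N-sulfonyl 2,3-dihydropyrrole: forward, N–S and C2–H are broken and sulfinate leaves. The sulfonyl groups that make nitrogen a competent nucleophile in ring closure thus also serve as leaving groups, so no oxidant is needed. The gain is a stable, isolable bis-enamide in place of an oxidation-prone bipyrrole. The forward step needs a base strong enough to remove a C–H that is activated only by nitrogen (or the allylic C3–H), followed by tautomerisation of 11.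

**10 ⇒ 8 (through 9).** The N1–C5 and N1'–C5' bonds are cut, which opens both rings to an acyclic C2-symmetric diyne bis-sulfonamide. The C4=C5 enamide comes directly from the alkyne, so the oxidation level is already correct. The forward step must put each nitrogen on the terminal carbon of its own alkyne.

- Considering only the strained 4-exo closure as the competitor is incomplete. In 8 every alkyne is homopropargylic to its own nitrogen but bis-homopropargylic to the neighbouring one.
- Under a cationic gold π-acid the neighbouring nitrogen could therefore attack the internal carbon in an unstrained 5-exo-dig closure.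
- The skeleton of 8 is kept, but the activation is chosen so that only the terminal carbon is electrophilic: a tungsten vinylidene. There the own nitrogen closes a five-membered ring and the neighbour could only close a six-membered one.
- For this, 8 must keep free N–H sulfonamides and unprotected terminal alkynes, since the 1,2-hydrogen shift needs the terminal C–H.

**8 ⇒ 6 + 7.** Two N–S(sulfonyl) bonds are cut. Exchanging the sulfinyl group for tosyl costs two steps but supplies the arenesulfinate leaving group used in the aromatisation. The forward step is bis-sulfonylation of a hindered vicinal diamine, one sulfonyl per nitrogen.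

**6 ⇒ 5.** The two N–S(sulfinyl) bonds are restored in the retro sense. The auxiliary is needed only to activate and stabilise the diimine, and acid removes it without touching the alkynes.

**5 ⇒ 3 + 4.** The C3–C4 and C5–C6 bonds of the octadiyne chain are cut (C2–C3 and C2'–C3' of the bipyrrole). Both carbons are imine carbons of a glyoxal diimine, and a propargyl nucleophile gives the homopropargylic amine directly. One correction to the usual shorthand: the zinc reagent formed from 4 is the allenyl isomer, which transfers a propargyl group by SE2′. This halves the molecule into a C2 unit and two C3 units. The forward step needs two additions and propargyl rather than allenyl transfer; the diastereoselectivity is immaterial because both centres are later destroyed.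

**3 ⇒ 1 + 2.** The two C=N bonds are cut, leaving glyoxal and the sulfinamide. The forward condensation must remove water from aqueous 1 and avoid oligomerisation, which the electron-poor sulfinyl groups help to prevent.

## Other disconnections considered

**Alternative 1:** One pyrrole ring is cut at C2–C3 and C4–C5; the other ring and the inter-ring bond are bought in aldehyde A1 (tert-butyl 2-formylpyrrole-1-carboxylate).

- **Forward key step:** the glycine-derived imine A2 is converted with AgOAc/Et3N into a silver azomethine ylide. This adds to the bis-sulfone A3, and DBU then expels both sulfinates to give the bipyrrole ester A4.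
- **In favour:** the route is convergent, aromatisation is built in, and the two-carbon partner is symmetrical, so no own-versus-neighbour ambiguity arises. On regiocontrol it is better than the chosen plan.
- **Against:** A4 carries an ester at C5 and a carbamate on the other nitrogen. Both must be removed (saponification with decarboxylation or bromodecarboxylation, and carbamate cleavage) before or during hexabromination. The C2 symmetry of 13 is not used, and one ring is not built at all.
- **Comparison:** the step count is about equal to, or slightly lower than, that of the chosen plan. The mechanism is a dipolar cycloaddition rather than a metal-mediated hydroamination. The product is a desymmetrised bipyrrole, useful for analogues but unnecessary here, whereas the chosen plan ends directly at the parent 12.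

**Alternative 2:** Both rings are cut at C3=C4 and C3'=C4'.

- **Forward key step:** the tetraene A5 undergoes twofold ring-closing metathesis with the second-generation Grubbs catalyst Cl2Ru(=CHPh)(H2IMes)(PCy3), which joins each N-allyl group to the vinyl group on its own carbon and gives the bis-3-pyrroline A6.
- **In favour:** five-membered metathesis of N-allyl sulfonamides is dependable. In A6 the C2–H is both allylic and next to nitrogen, so sulfinate elimination should be easier than from 10. On that point it is better than the chosen plan.
- **Against:** A5 needs a twofold vinyl addition to 3 (whichever enantiomer leads to the 3R,4R series) and an extra N-allylation, so the route is one step longer. A ruthenium catalyst is needed. An analogous neighbour problem exists, since an N-allyl group can also close a six-membered ring with the vinyl group on the adjacent carbon.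
- **Comparison:** the use of glyoxal and of symmetry is the same. The ring-forming bond is C=C under neutral conditions rather than C–N under basic ones. Step economy is slightly worse; the aromatisation is equal or better.

**Alternative 3:** The C2–C2' bond is taken from oxidative alkyne coupling and the rings are cut at N1–C2 and N1'–C2'.

- **Forward key step:** sulfonamide A7 is dimerised by Glaser–Hay coupling (CuCl, TMEDA, O2) to the diyne A8. Ph3PAuCl/AgOTf (univalent gold) then adds each nitrogen to the inner diyne carbon in a 5-endo-dig closure, giving A9.
- **In favour:** the route is short (about five steps from A7) and has no stereocentre or auxiliary. Each nitrogen can reach only one alkyne carbon in a sensible ring. On step economy and regiocontrol it is better than the chosen plan.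
- **Against:** after the first closure the remaining alkyne is conjugated to an enamide and is open to further gold chemistry or hydration. A9 is a conjugated bis-enamide diene, sensitive to acid and air. The aromatisation must remove a C–H no more activated than in 10, so on that point the two are equal.
- **Comparison:** structurally both plans exploit the symmetry. Mechanistically this one relies on gold π-activation of an internal diyne, the chosen plan on a vinylidene at a terminal alkyne. The chosen plan's advantage is limited to non-conjugated, isolable enamide intermediates and basic conditions throughout.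

Key step: step 5

Assumption: the (4R,5R) configuration drawn for 5 to 10 is set by a chair-like chelated addition to each sulfinimine, 2 being defined as the enantiomer that gives it; either diastereomer would serve, because both stereocentres are destroyed in step 6.

## Route

**Step 1**
Reactants: 1 glyoxal (40 wt % aqueous solution); 2 chiral 2-methylpropane-2-sulfinamide (enantiomer chosen for the 4R,5R configuration of 5)
Product: 3 N,N'-[(1E,2E)-ethane-1,2-diylidene]bis(2-methylpropane-2-sulfinamide)
Conditions: 2 (2.1 equiv), anhydrous CuSO4 (5 equiv), CH2Cl2, rt
Reagents that add atoms: none
Why: Twofold sulfinimine formation (condensation of a sulfinamide with an aldehyde under Lewis-acidic dehydration); the electron-poor sulfinyl groups should keep the 1,2-diimine from oligomerising, and sulfur is not touched.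

**Step 2**
Reactants: 3 N,N'-[(1E,2E)-ethane-1,2-diylidene]bis(2-methylpropane-2-sulfinamide); 4 propargyl bromide
Product: 5 N,N'-[(4R,5R)-octa-1,7-diyne-4,5-diyl]bis(2-methylpropane-2-sulfinamide)
Conditions: 4 (5 equiv), activated Zn dust (6 equiv), THF, 0 °C; then 3, −78 °C → rt; aq NH4Cl
Reagents that add atoms: none
Why: Barbier-type propargylation of a sulfinimine: allenylzinc bromide transfers a propargyl group by SE2′ through a six-membered chair-like chelate to the sulfinyl group, so the chosen enantiomer of the sulfur auxiliary should direct attack to the Re face of each sulfinimine and set R at both carbons. The second imine reacts in the same way, which should give the C2-symmetric diastereomer.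

**Step 3**
Reactants: 5 N,N'-[(4R,5R)-octa-1,7-diyne-4,5-diyl]bis(2-methylpropane-2-sulfinamide)
Product: 6 (4R,5R)-octa-1,7-diyne-4,5-diamine dihydrochloride
Conditions: HCl (4 M in dioxane, 5 equiv), MeOH, 0 °C → rt; Et2O trituration
Reagents that add atoms: hydrogen chloride, Cl
Why: Acidic methanolysis of the N–S bond of a tert-butanesulfinamide, the standard removal of this auxiliary; terminal alkynes and the C–N stereocentres should be inert, and the salt should precipitate free of the sulfinate ester.

**Step 4**
Reactants: 6 (4R,5R)-octa-1,7-diyne-4,5-diamine dihydrochloride; 7 p-toluenesulfonyl chloride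
Product: 8 N,N'-[(4R,5R)-octa-1,7-diyne-4,5-diyl]bis(4-methylbenzenesulfonamide)
Conditions: 7 (2.3 equiv), Et3N (6 equiv), DMAP (5 mol %), CH2Cl2, 0 °C → rt
Reagents that add atoms: none
Why: N-sulfonylation of primary amines freed in situ from their salt; an α-branched primary amine should take one sulfonyl group only, leaving the N–H needed in step 5.

**Step 5**
Reactants: 8 N,N'-[(4R,5R)-octa-1,7-diyne-4,5-diyl]bis(4-methylbenzenesulfonamide)
Product: 10 (2R,2'R)-1,1'-bis(4-methylbenzenesulfonyl)-2,2',3,3'-tetrahydro-1H,1'H-2,2'-bipyrrole, via monocyclised alkynyl sulfonamide 9 (not isolated)
Conditions: W(CO)6 (25 mol %), Et3N (10 equiv), THF, hν (350 nm), 55 °C, Ar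
Reagents that add atoms: none
Why: Photolysis of W(CO)6 gives a zerovalent W(CO)5 fragment that binds each terminal alkyne and rearranges it by a 1,2-hydrogen shift to a vinylidene, whose α-carbon (the former terminal carbon) is the only electrophilic site; the sulfonamide nitrogen, assisted by Et3N, adds there and protonolysis of the C–W bond releases the enamide and the metal fragment. The closest known reaction type is the tungsten- or molybdenum-vinylidene endo-cycloisomerisation of terminal homopropargyl alcohols, carbamates and sulfonamides to 2,3-dihydrofurans and 2,3-dihydropyrroles. Ring A closes by N1–C5 bond formation in a 5-endo-dig sense (counted on the alkyne) to give 9, and ring B closes in the same way by N1'–C5' bond formation to give 10, each with the C4=C5 double bond in the ring. No stereocentre is created, and C2 and C2' are not epimerisable under these conditions, so the (R,R) backbone is carried through unchanged. The selectivity needed is twofold: the terminal rather than the internal carbon, and each nitrogen onto its own alkyne rather than its neighbour's. The vinylidene mechanism removes the internal carbon as an electrophile, which is the reason for not using a cationic gold π-acid such as Ph3PAuNTf2 (univalent gold), under which the neighbouring sulfonamide could reach the internal carbon by an unstrained 5-exo-dig closure. At the terminal carbon the own nitrogen closes a five-membered ring while the neighbouring one would have to close a six-membered ring, so the homopropargylic relationship built into 8 should decide in favour of 10. The amine keeps the medium basic, so the enamide of 9 is not protonated to an N-sulfonyliminium ion that the remaining N–H could trap.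

**Step 6**
Reactants: 10 (2R,2'R)-1,1'-bis(4-methylbenzenesulfonyl)-2,2',3,3'-tetrahydro-1H,1'H-2,2'-bipyrrole
Product: 12 1H,1'H-2,2'-bipyrrole, via 3H,3'H-2,2'-bipyrrole 11 (not isolated)
Conditions: t-BuOK (5 equiv), DMSO, rt → 50 °C, Ar; aq NH4Cl
Reagents that add atoms: none
Why: Base-induced elimination of p-toluenesulfinate across N1–C2 of each N-sulfonyl dihydropyrrole, the known sulfinate-elimination aromatisation of N-sulfonyl pyrrolines, followed by a base-mediated proton shift of the 3H-pyrrole to the aromatic 1H-tautomer. Should the allylic C3–H be removed instead, the 2H-tautomer would form and would reach the same product; both stereocentres vanish here.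

**Step 7**
Reactants: 12 1H,1'H-2,2'-bipyrrole
Product: 13 3,3',4,4',5,5'-hexabromo-1H,1'H-2,2'-bipyrrole
Conditions: NBS (6.3 equiv), THF, −78 → 0 °C, dark, Ar
Reagents that add atoms: N-bromosuccinimide, O=C1CCC(=O)N1Br
Why: Sixfold electrophilic aromatic bromination of an electron-rich pyrrole; the six ring C–H positions are the only ones available, so exhaustive substitution needs no regiocontrol, and low temperature with a mild bromine source should limit oxidation of the core.

## Compound list

1 | glyoxal (40 wt % in water) | O=CC=O | starting material
2 | 2-methylpropane-2-sulfinamide (one enantiomer; sulfur stereocentres left unspecified in the SMILES of 2, 3, 5 and F2) | CC(C)(C)S(=O)N | starting material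
3 | N,N'-[(1E,2E)-ethane-1,2-diylidene]bis(2-methylpropane-2-sulfinamide) (C2-symmetric diastereomer) | CC(C)(C)S(=O)/N=C/C=N/S(=O)C(C)(C)C | intermediate
4 | propargyl bromide (3-bromoprop-1-yne) | C#CCBr | starting material
5 | N,N'-[(4R,5R)-octa-1,7-diyne-4,5-diyl]bis(2-methylpropane-2-sulfinamide) | C#CC[C@@H](NS(=O)C(C)(C)C)[C@@H](CC#C)NS(=O)C(C)(C)C | intermediate
6 | (4R,5R)-octa-1,7-diyne-4,5-diamine dihydrochloride | C#CC[C@@H](N)[C@@H](CC#C)N.Cl.Cl | intermediate
7 | p-toluenesulfonyl chloride | Cc1ccc(cc1)S(Cl)(=O)=O | starting material
8 | N,N'-[(4R,5R)-octa-1,7-diyne-4,5-diyl]bis(4-methylbenzenesulfonamide) | C#CC[C@@H](NS(=O)(=O)c1ccc(C)cc1)[C@@H](CC#C)NS(=O)(=O)c1ccc(C)cc1 | intermediate (key-step precursor)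
9 | N-{(1R)-1-[(2R)-1-(4-methylbenzenesulfonyl)-2,3-dihydro-1H-pyrrol-2-yl]but-3-yn-1-yl}-4-methylbenzenesulfonamide | C1=CC[C@@H](N1S(=O)(=O)c1ccc(C)cc1)[C@@H](CC#C)NS(=O)(=O)c1ccc(C)cc1 | intermediate (not isolated)
10 | (2R,2'R)-1,1'-bis(4-methylbenzenesulfonyl)-2,2',3,3'-tetrahydro-1H,1'H-2,2'-bipyrrole | C1=CC[C@@H](N1S(=O)(=O)c1ccc(C)cc1)[C@@H](CC=C2)N2S(=O)(=O)c1ccc(C)cc1 | intermediate (key-step product)
11 | 3H,3'H-2,2'-bipyrrole | N1=C(CC=C1)C1=NC=CC1 | intermediate (not isolated)
12 | 1H,1'H-2,2'-bipyrrole | c1cc([nH]c1)-c1ccc[nH]1 | intermediate
13 | 3,3',4,4',5,5'-hexabromo-1H,1'H-2,2'-bipyrrole | Brc1[nH]c(-c2[nH]c(Br)c(Br)c2Br)c(Br)c1Br | target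

## Step count and least certain steps

Total step count: 7. Longest linear sequence: 7 steps (1 → 13).

**Step 5 (key step).** The two nitrogens may compete for the same activated alkyne. The neighbouring sulfonamide could close a six-membered ring at the vinylidene carbon, or, if the tungsten fragment acts as a simple π-acid, attack the internal carbon in an exo mode. The catalyst may also decay before the second ring has closed. The fallback sets out from 8 and places the electrophile on the terminal carbon by hydroboration instead of metal catalysis. Both alkynes are hydroborated in the anti-Markovnikov sense with Cy2BH (excess, THF, 0 °C → rt) and oxidised with NaBO3·4H2O to aldehydes. These should close spontaneously on the adjacent sulfonamide to the bis-hemiaminal (2R,2'R)-1,1'-bis(4-methylbenzenesulfonyl)-2,2'-bipyrrolidine-5,5'-diol F1. Dehydration of F1 with trifluoroacetic anhydride and 2,6-lutidine in toluene (0 → 80 °C) then gives the enamides and returns to the route at 10.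

**Step 2.** The second addition to the mono-adduct may be slow. Some allenyl rather than propargyl transfer may occur, and facial control may be imperfect, giving diastereomer mixtures that are harmless for the end product but awkward to purify. The fallback sets out from 3 and uses a silyl-capped reagent that cannot deliver an allene. Addition of 3-(trimethylsilyl)propargyl bromide with In powder (THF, rt) to 3, of the handedness that delivers the 4R,5R adduct, should give N,N'-[(4R,5R)-1,8-bis(trimethylsilyl)octa-1,7-diyne-4,5-diyl]bis(2-methylpropane-2-sulfinamide) F2. Desilylation of F2 with K2CO3 in MeOH returns to the route at 5.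

**Step 6.** Deprotonation of a C–H activated only by nitrogen may be slow, so that elimination stops after one ring, or the strongly basic medium may degrade the enamide before sulfinate is lost. The fallback sets out from 10 and replaces elimination by dehydrogenation. DDQ (2.2 equiv, toluene, 80 °C) should give 1,1'-bis(4-methylbenzenesulfonyl)-1H,1'H-2,2'-bipyrrole F3. Cleavage of the N-sulfonyl groups of F3 with NaOH in MeOH/THF (60 °C) returns to the route at 12.

**Step 7.** Oxidative coupling or decomposition of the electron-rich, unprotected bipyrrole may compete with substitution, and substitution may be incomplete, giving mixtures of lower bromides. The fallback sets out from 10 and brominates a deactivated, oxidation-resistant core before freeing the nitrogens. DDQ dehydrogenation gives 1,1'-bis(4-methylbenzenesulfonyl)-1H,1'H-2,2'-bipyrrole F3. Exhaustive bromination of F3 with excess Br2 (AcOH, NaOAc, 60–80 °C) should give 3,3',4,4',5,5'-hexabromo-1,1'-bis(4-methylbenzenesulfonyl)-1H,1'H-2,2'-bipyrrole F4, although the hindered 3,3'-positions are expected to react slowly. Removal of the sulfonyl groups from F4 with NaOH in MeOH/THF returns to the route at 13.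

## Further compounds

F1 | step 5 | (2R,2'R)-1,1'-bis(4-methylbenzenesulfonyl)-2,2'-bipyrrolidine-5,5'-diol (hemiaminal carbons undefined) | OC1CC[C@@H](N1S(=O)(=O)c1ccc(C)cc1)[C@@H](CCC2O)N2S(=O)(=O)c1ccc(C)cc1
F2 | step 2 | N,N'-[(4R,5R)-1,8-bis(trimethylsilyl)octa-1,7-diyne-4,5-diyl]bis(2-methylpropane-2-sulfinamide) | C[Si](C)(C)C#CC[C@@H](NS(=O)C(C)(C)C)[C@@H](CC#C[Si](C)(C)C)NS(=O)C(C)(C)C
F3 | step 6 | 1,1'-bis(4-methylbenzenesulfonyl)-1H,1'H-2,2'-bipyrrole | Cc1ccc(cc1)S(=O)(=O)n1cccc1-c1cccn1S(=O)(=O)c1ccc(C)cc1
F4 | step 7 | 3,3',4,4',5,5'-hexabromo-1,1'-bis(4-methylbenzenesulfonyl)-1H,1'H-2,2'-bipyrrole | Cc1ccc(cc1)S(=O)(=O)n1c(Br)c(Br)c(Br)c1-c1c(Br)c(Br)c(Br)n1S(=O)(=O)c1ccc(C)cc1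
A1 | alternative 1 | tert-butyl 2-formyl-1H-pyrrole-1-carboxylate | O=Cc1cccn1C(=O)OC(C)(C)C
A2 | alternative 1 | ethyl N-{(E)-[1-(tert-butoxycarbonyl)-1H-pyrrol-2-yl]methylidene}glycinate | CCOC(=O)C/N=C/c1cccn1C(=O)OC(C)(C)C
A3 | alternative 1 | (E)-1,2-bis(phenylsulfonyl)ethene | O=S(=O)(/C=C/S(=O)(=O)c1ccccc1)c1ccccc1
A4 | alternative 1 | ethyl 1'-(tert-butoxycarbonyl)-1H,1'H-2,2'-bipyrrole-5-carboxylate | CCOC(=O)c1ccc([nH]1)-c1cccn1C(=O)OC(C)(C)C
A5 | alternative 2 | N,N'-[(3R,4R)-hexa-1,5-diene-3,4-diyl]bis[4-methyl-N-(prop-2-en-1-yl)benzenesulfonamide] | C=CCN(S(=O)(=O)c1ccc(C)cc1)[C@H](C=C)[C@@H](C=C)N(CC=C)S(=O)(=O)c1ccc(C)cc1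
A6 | alternative 2 | (2R,2'R)-1,1'-bis(4-methylbenzenesulfonyl)-2,2',5,5'-tetrahydro-1H,1'H-2,2'-bipyrrole | C1CN(S(=O)(=O)c3ccc(C)cc3)[C@H](C=1)[C@@H](C=2)N(S(=O)(=O)c3ccc(C)cc3)CC2
A7 | alternative 3 | N-(but-3-yn-1-yl)-4-methylbenzenesulfonamide | C#CCCNS(=O)(=O)c1ccc(C)cc1
A8 | alternative 3 | N,N'-(octa-3,5-diyne-1,8-diyl)bis(4-methylbenzenesulfonamide) | Cc1ccc(cc1)S(=O)(=O)NCCC#CC#CCCNS(=O)(=O)c1ccc(C)cc1
A9 | alternative 3 | 1,1'-bis(4-methylbenzenesulfonyl)-4,4',5,5'-tetrahydro-1H,1'H-2,2'-bipyrrole | Cc1ccc(cc1)S(=O)(=O)N1CCC=C1C1=CCCN1S(=O)(=O)c1ccc(C)cc1
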